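**Retrosynthetic overview**

1. The last operation is global hydrogenolysis of nona-O-benzyl ether 13. Before it, the bond between flavan C4 and flavonol C5 is cut, giving flavonol 5-triflate 12 and the 3,4-epoxide 9 of a (2S)-flav-3-ene; they are joined by a nickel/titanocene reductive cross-electrophile coupling that opens the oxirane.
2. Enabling feature, flavan half: C4 is benzylic to ring A and conjugated through C4a with O7 (para) and O1 (ortho). Only the oxirane C4–O bond is therefore cleaved by single-electron transfer, and the C3 titanium alkoxide beside the planar C4 radical sends the aryl group in trans.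
3. Enabling feature, flavonol half: C5 lies peri to the C4 carbonyl of the pyranone ring. The hydrogen-bonded 5-OH of gossypetin is the one hydroxyl that escapes benzylation, so the triflate lands on C5, and the carbonyl chelates nickel after insertion. Electrophilic substitution would attack C6 instead.
4. Flavan half: ring A is bought (gallacetophenone), the pyranone ring is closed first (chromone 4), ring B is added by asymmetric conjugate addition (sets C2), then C4=O is converted to C3=C4 and to the oxirane anti to the 2-aryl group.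
5. Flavonol half: all three rings are bought as gossypetin; benzylation and triflation follow. Order of events: pyranone ring, C2, oxirane, coupling (C3, C4 and the inter-flavonoid bond), debenzylation.

Key step: step 9

Assumption: gossypetin (10) is taken as a commercial flavonol, and the sense of induction of t-BuPyOx known for simple chromones is taken to hold for chromone 4, so that the (R)-ligand delivers the 2S flavanone.

**Route**

Step 1
Reactants: 1 gallacetophenone (1-(2,3,4-trihydroxyphenyl)ethan-1-one)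
Product: 2 1-[3,4-bis(benzyloxy)-2-hydroxyphenyl]ethan-1-one
Conditions: BnBr (2.1 equiv), K2CO3, DMF, 25 °C
Reagents that add atoms: benzyl bromide, BrCc1ccccc1
Why: Williamson etherification; the 2-hydroxyl is hydrogen-bonded to the acetyl carbonyl and is the least nucleophilic, so two equivalents of benzyl bromide should alkylate O3 and O4 only.

Step 2
Reactants: 2 1-[3,4-bis(benzyloxy)-2-hydroxyphenyl]ethan-1-one
Product: 4 7,8-bis(benzyloxy)-4H-chromen-4-one, via enaminone 3 (not isolated)
Conditions: Me2NCH(OMe)2, toluene, 100 °C; then conc. HCl, CH2Cl2, 25 °C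
Reagents that add atoms: N,N-dimethylformamide dimethyl acetal, COC(OC)N(C)C
Why: Condensation of the methyl ketone with the amide acetal gives the enaminone, and acid-induced conjugate addition of the phenol with loss of dimethylamine closes the pyranone ring (standard enaminone chromone synthesis).

Step 3
Reactants: 4 7,8-bis(benzyloxy)-4H-chromen-4-one; 5 [3,4-bis(benzyloxy)phenyl]boronic acid
Product: 6 (2S)-7,8-bis(benzyloxy)-2-[3,4-bis(benzyloxy)phenyl]-2,3-dihydro-4H-chromen-4-one
Conditions: Pd(OCOCF3)2 (5 mol %), (R)-t-BuPyOx (6 mol %), NH4PF6 (30 mol %), H2O (5 equiv), ClCH2CH2Cl, 60 °C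
Reagents that add atoms: none
Why: Palladium-catalysed asymmetric conjugate addition of an arylboronic acid to a chromone (arylpalladium insertion, then protonolysis of the palladium enolate by water); the pyridine–oxazoline ligand sets C2, and the non-basic medium avoids retro-oxa-Michael racemization.

Step 4
Reactants: 6 (2S)-7,8-bis(benzyloxy)-2-[3,4-bis(benzyloxy)phenyl]-2,3-dihydro-4H-chromen-4-one
Product: 7 (2S,4S)-7,8-bis(benzyloxy)-2-[3,4-bis(benzyloxy)phenyl]-3,4-dihydro-2H-chromen-4-ol (2,4-cis)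
Conditions: NaBH4, THF/MeOH, 0 °C
Reagents that add atoms: none
Why: Hydride reduction of the ketone; axial attack should give mainly the 2,4-cis alcohol, and the C4 configuration is of no consequence because it is erased in step 5.

Step 5
Reactants: 7 (2S,4S)-7,8-bis(benzyloxy)-2-[3,4-bis(benzyloxy)phenyl]-3,4-dihydro-2H-chromen-4-ol
Product: 8 (2S)-7,8-bis(benzyloxy)-2-[3,4-bis(benzyloxy)phenyl]-2H-chromene
Conditions: Burgess reagent (methyl N-(triethylammoniosulfonyl)carbamate), THF, 50 °C; product kept cold and in the dark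
Reagents that add atoms: none
Why: Burgess dehydration of the p-alkoxybenzylic alcohol through its sulfamate under neutral conditions, which avoids acid that could ionize the C2–O1 bond and erode the C2 configuration.

Step 6
Reactants: 8 (2S)-7,8-bis(benzyloxy)-2-[3,4-bis(benzyloxy)phenyl]-2H-chromene
Product: 9 (2R,3S,4S)-7,8-bis(benzyloxy)-2-[3,4-bis(benzyloxy)phenyl]-3,4-epoxy-3,4-dihydro-2H-chromene (oxirane oxygen on the face opposite the 2-aryl group)
Conditions: dimethyldioxirane (1.1 equiv, acetone solution), CH2Cl2, −20 °C; volatiles removed at 0 °C, crude used at once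
Reagents that add atoms: dimethyldioxirane, CC1(C)OO1
Why: Neutral dioxirane epoxidation of the electron-rich styrene-type C3=C4 bond; attack on the face opposite the C2 aryl group (substrate control) sets the C3 and C4 oxygen, and the acid-free medium lets the labile p-alkoxybenzylic oxirane survive.

Step 7
Reactants: 10 gossypetin (3,5,7,8,3',4'-hexahydroxyflavone)
Product: 11 3,7,8-tris(benzyloxy)-2-[3,4-bis(benzyloxy)phenyl]-5-hydroxy-4H-chromen-4-one
Conditions: BnBr (5.3 equiv), K2CO3, degassed DMF, 40 °C, argon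
Reagents that add atoms: benzyl bromide, BrCc1ccccc1
Why: Williamson etherification; the 5-hydroxyl is chelated to the C4 carbonyl and should stay free, as is usual for 5-hydroxyflavones, and exclusion of air protects the oxidizable ring A.

Step 8
Reactants: 11 3,7,8-tris(benzyloxy)-2-[3,4-bis(benzyloxy)phenyl]-5-hydroxy-4H-chromen-4-one
Product: 12 3,7,8-tris(benzyloxy)-2-[3,4-bis(benzyloxy)phenyl]-4-oxo-4H-chromen-5-yl trifluoromethanesulfonate
Conditions: Tf2O, pyridine, CH2Cl2, 0 to 25 °C
Reagents that add atoms: trifluoromethanesulfonic anhydride, O=S(=O)(OS(=O)(=O)C(F)(F)F)C(F)(F)F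
Why: O-sulfonylation of the chelated phenol, the usual way to turn the 5-hydroxyl of a flavone into a cross-coupling handle.

Step 9
Reactants: 9 (2R,3S,4S)-7,8-bis(benzyloxy)-2-[3,4-bis(benzyloxy)phenyl]-3,4-epoxy-3,4-dihydro-2H-chromene; 12 3,7,8-tris(benzyloxy)-2-[3,4-bis(benzyloxy)phenyl]-4-oxo-4H-chromen-5-yl trifluoromethanesulfonate
Product: 13 3,7,8-tris(benzyloxy)-2-[3,4-bis(benzyloxy)phenyl]-5-{(2R,3S,4R)-7,8-bis(benzyloxy)-2-[3,4-bis(benzyloxy)phenyl]-3-hydroxy-3,4-dihydro-2H-chromen-4-yl}-4H-chromen-4-one (2,3-trans-3,4-trans)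
Conditions: NiCl2(dme) (15 mol %), 2,2'-bipyridine (15 mol %), Cp2TiCl2 (25 mol %), Mn powder (3 equiv), Et3N·HCl (2 equiv), DMPU/THF, 25 °C; 9 (1.5 equiv) added slowly
Reagents that add atoms: none
Why: Zerovalent nickel bound to 2,2'-bipyridine should insert into the C5–OTf bond of 12, where the peri C4 carbonyl oxygen closes a five-membered chelate on the arylnickel, while Cp2TiCl (trivalent titanium, formed from Cp2TiCl2 and Mn) opens oxirane 9 by single-electron transfer at the C4–O bond; the C4 radical is captured by the arylnickel, reductive elimination from trivalent nickel forms the C4–C5 bond, and Et3N·HCl frees the product from the tetravalent titanium alkoxide. The closest known reaction type is the nickel/titanocene-cocatalysed reductive cross-electrophile coupling of epoxides with aryl halides and a vinyl triflate, in which 1,2-disubstituted cyclic epoxides give trans-2-aryl alcohols; here an aryl triflate activated by an ortho carbonyl is used, with chloride supplied by Et3N·HCl. No ring is closed; the oxirane is opened and the pyran ring of the flavan stays intact. The new stereocenter C4 is controlled by C3, because the planar benzylic radical is attacked on the face opposite the bulky C3–O–TiCp2Cl group, which gives the 3,4-trans (all-equatorial 2,3-trans-3,4-trans) isomer; C3 keeps the configuration set in step 6 since its C–O bond is never broken, and C2 is untouched. The step needs cleavage at C4 rather than C3 (secured by benzylic stabilization from ring A with O7 para and O1 ortho to C4a), cross- rather than homo-coupling (the triflate reacts only with nickel, the oxirane only with titanium) and tolerance of the flavonol carbonyl (a vinylogous ester that is hard to reduce).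

Step 10
Reactants: 13 nona-O-benzyl ether (name as in step 9)
Product: 14 2-(3,4-dihydroxyphenyl)-5-[(2R,3S,4R)-2-(3,4-dihydroxyphenyl)-3,7,8-trihydroxy-3,4-dihydro-2H-chromen-4-yl]-3,7,8-trihydroxy-4H-chromen-4-one (CNP0395591.2)
Conditions: H2 (1 atm), Pd(OH)2/C, THF/MeOH, 25 °C; filtration under argon, Sephadex LH-20
Reagents that add atoms: none
Why: Hydrogenolysis of nine benzyl ethers; the tetrasubstituted conjugated C2=C3 bond of the flavonol and the cyclic benzylic C2–O1 ether of the flavan should survive at 1 atm, as in the deprotection of benzylated proanthocyanidins, and no stereocenter is touched.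

**Compound list**

1 | gallacetophenone, 1-(2,3,4-trihydroxyphenyl)ethan-1-one | CC(=O)c1ccc(O)c(O)c1O | starting material
2 | 1-[3,4-bis(benzyloxy)-2-hydroxyphenyl]ethan-1-one | CC(=O)c1ccc(OCc2ccccc2)c(OCc2ccccc2)c1O | intermediate
3 | (E)-1-[3,4-bis(benzyloxy)-2-hydroxyphenyl]-3-(dimethylamino)prop-2-en-1-one (enaminone, not isolated) | CN(C)/C=C/C(=O)c1ccc(OCc2ccccc2)c(OCc2ccccc2)c1O | intermediate
4 | 7,8-bis(benzyloxy)-4H-chromen-4-one | O=c1ccoc2c(OCc3ccccc3)c(OCc3ccccc3)ccc12 | intermediate
5 | [3,4-bis(benzyloxy)phenyl]boronic acid | OB(O)c1ccc(OCc2ccccc2)c(OCc2ccccc2)c1 | starting material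
6 | (2S)-7,8-bis(benzyloxy)-2-[3,4-bis(benzyloxy)phenyl]-2,3-dihydro-4H-chromen-4-one | O=C1C[C@@H](c2ccc(OCc3ccccc3)c(OCc3ccccc3)c2)Oc2c(OCc3ccccc3)c(OCc3ccccc3)ccc12 | intermediate
7 | (2S,4S)-7,8-bis(benzyloxy)-2-[3,4-bis(benzyloxy)phenyl]-3,4-dihydro-2H-chromen-4-ol | O[C@H]1C[C@@H](c2ccc(OCc3ccccc3)c(OCc3ccccc3)c2)Oc2c(OCc3ccccc3)c(OCc3ccccc3)ccc12 | intermediate
8 | (2S)-7,8-bis(benzyloxy)-2-[3,4-bis(benzyloxy)phenyl]-2H-chromene | C1=C[C@@H](c2ccc(OCc3ccccc3)c(OCc3ccccc3)c2)Oc2c(OCc3ccccc3)c(OCc3ccccc3)ccc12 | intermediate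
9 | (2R,3S,4S)-7,8-bis(benzyloxy)-2-[3,4-bis(benzyloxy)phenyl]-3,4-epoxy-3,4-dihydro-2H-chromene | O1[C@H]2c3ccc(OCc4ccccc4)c(OCc4ccccc4)c3O[C@H](c3ccc(OCc4ccccc4)c(OCc4ccccc4)c3)[C@@H]12 | intermediate
10 | gossypetin, 3,5,7,8,3',4'-hexahydroxyflavone | O=c1c(O)c(-c2ccc(O)c(O)c2)oc2c(O)c(O)cc(O)c12 | starting material
11 | 3,7,8-tris(benzyloxy)-2-[3,4-bis(benzyloxy)phenyl]-5-hydroxy-4H-chromen-4-one | O=c1c(OCc2ccccc2)c(-c2ccc(OCc3ccccc3)c(OCc3ccccc3)c2)oc2c(OCc3ccccc3)c(OCc3ccccc3)cc(O)c12 | intermediate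
12 | 3,7,8-tris(benzyloxy)-2-[3,4-bis(benzyloxy)phenyl]-4-oxo-4H-chromen-5-yl trifluoromethanesulfonate | O=c1c(OCc2ccccc2)c(-c2ccc(OCc3ccccc3)c(OCc3ccccc3)c2)oc2c(OCc3ccccc3)c(OCc3ccccc3)cc(OS(=O)(=O)C(F)(F)F)c12 | intermediate
13 | 3,7,8-tris(benzyloxy)-2-[3,4-bis(benzyloxy)phenyl]-5-{(2R,3S,4R)-7,8-bis(benzyloxy)-2-[3,4-bis(benzyloxy)phenyl]-3-hydroxy-3,4-dihydro-2H-chromen-4-yl}-4H-chromen-4-one | O=c1c(OCc2ccccc2)c(-c2ccc(OCc3ccccc3)c(OCc3ccccc3)c2)oc2c(OCc3ccccc3)c(OCc3ccccc3)cc([C@@H]3c4ccc(OCc5ccccc5)c(OCc5ccccc5)c4O[C@H](c4ccc(OCc5ccccc5)c(OCc5ccccc5)c4)[C@H]3O)c12 | intermediate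
14 | 2-(3,4-dihydroxyphenyl)-5-[(2R,3S,4R)-2-(3,4-dihydroxyphenyl)-3,7,8-trihydroxy-3,4-dihydro-2H-chromen-4-yl]-3,7,8-trihydroxy-4H-chromen-4-one | O=c1c(O)c(-c2ccc(O)c(O)c2)oc2c(O)c(O)cc([C@@H]3c4ccc(O)c(O)c4O[C@H](c4ccc(O)c(O)c4)[C@H]3O)c12 | target

**Step count and risks**

Total step count: 10. Longest linear sequence: 8 (steps 1 to 6, 9 and 10).

Steps most likely to fail:

Step 9. Capture of the C4 radical by the crowded peri arylnickel may be slower than a second reduction by trivalent titanium, which would deoxygenate the oxirane back to 8. The Lewis-acidic medium may also ionize the oxirane (hydride shift to the flavan-3-one) before single-electron opening, and 12 may suffer hydrodetriflation. The fallback replaces the sp3–sp2 coupling by an sp2–sp2 coupling followed by stereoselective hydration; it sets out from 6 and 12 and comes back at 13.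
- Flavanone 6 is triflated by soft enolization (Tf2O, 2,6-di-tert-butyl-4-methylpyridine, CH2Cl2, 0 °C; no enolate, hence no ring opening) to (2S)-7,8-bis(benzyloxy)-2-[3,4-bis(benzyloxy)phenyl]-2H-chromen-4-yl trifluoromethanesulfonate F1.
- Miyaura borylation (B2pin2, PdCl2(PPh3)2, PPh3, KOPh, toluene, 50 °C) should give the 4-(pinacolboryl)flav-3-ene F2.
- Suzuki–Miyaura coupling with 12 (Pd(OAc)2, SPhos, K3PO4, toluene/H2O, 80 °C) should give the 4-(flavonol-5-yl)flav-3-ene F3.
- Hydroboration–oxidation (BH3·SMe2, THF, 0 °C; then NaBO3·4H2O) on the face opposite the 2-aryl group should add H to C4 and OH to C3 syn, which is the 2,3-trans-3,4-trans alcohol 13.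

Step 6. The p-alkoxybenzylic oxirane may ionize during its formation or on concentration (ring opening, rearrangement, oligomerization), and facial selectivity may be incomplete. The fallback uses a stable benzylic chloride as the radical precursor; it sets out from 8 and comes back at 13.
- Dihydroxylation anti to the 2-aryl group (OsO4 cat., N-methylmorpholine N-oxide, acetone/H2O) should give the (2R,3S,4S)-3,4-cis-diol F4.
- Orthoester formation and chloride opening (MeC(OMe)3, PPTS; then Me3SiCl, CH2Cl2) should give the 4-chloro-3-acetate F5, with chloride at the benzylic carbon; its C4 configuration does not matter, since C4 becomes a radical.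
- Nickel-catalysed reductive coupling of this secondary benzylic chloride with 12 (NiCl2(dme), 4,4'-di-tert-butyl-2,2'-bipyridine, Mn powder, DMA, 25 °C) should give the 3-O-acetate F6, the aryl entering trans to the acetoxy group.
- Methanolysis (K2CO3, MeOH) gives 13.

Step 3. Insertion into the electron-rich 7-alkoxychromone may be slow, with protodeboronation of 5 taking over, or the enantioselectivity may be insufficient. The fallback builds the racemic flavanone and resolves it in the reduction; it sets out from 2 and comes back at 7.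
- Claisen–Schmidt condensation of 2 with 3,4-bis(benzyloxy)benzaldehyde (KOH, EtOH, 25 °C) should give the 2'-hydroxychalcone F7.
- Cyclization (NaOAc, EtOH, reflux) gives the racemic flavanone F8.
- Asymmetric transfer hydrogenation with kinetic resolution (RuCl(p-cymene)[(S,S)-TsDPEN], HCO2H/Et3N, EtOAc, 25 °C) should reduce only the 2S enantiomer, to the cis alcohol 7; the unreduced 2R ketone is removed by chromatography.

**Further compounds**

F1 | step 9 | (2S)-7,8-bis(benzyloxy)-2-[3,4-bis(benzyloxy)phenyl]-2H-chromen-4-yl trifluoromethanesulfonate | O=S(=O)(OC1=C[C@@H](c2ccc(OCc3ccccc3)c(OCc3ccccc3)c2)Oc2c(OCc3ccccc3)c(OCc3ccccc3)ccc12)C(F)(F)F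
F2 | step 9 | (2S)-7,8-bis(benzyloxy)-2-[3,4-bis(benzyloxy)phenyl]-4-(4,4,5,5-tetramethyl-1,3,2-dioxaborolan-2-yl)-2H-chromene | CC1(C)OB(OC1(C)C)C1=C[C@@H](c2ccc(OCc3ccccc3)c(OCc3ccccc3)c2)Oc2c(OCc3ccccc3)c(OCc3ccccc3)ccc12
F3 | step 9 | 3,7,8-tris(benzyloxy)-2-[3,4-bis(benzyloxy)phenyl]-5-{(2S)-7,8-bis(benzyloxy)-2-[3,4-bis(benzyloxy)phenyl]-2H-chromen-4-yl}-4H-chromen-4-one | O=c1c(OCc2ccccc2)c(-c2ccc(OCc3ccccc3)c(OCc3ccccc3)c2)oc2c(OCc3ccccc3)c(OCc3ccccc3)cc(C3=C[C@@H](c4ccc(OCc5ccccc5)c(OCc5ccccc5)c4)Oc4c(OCc5ccccc5)c(OCc5ccccc5)ccc34)c12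
F4 | step 6 | (2R,3S,4S)-7,8-bis(benzyloxy)-2-[3,4-bis(benzyloxy)phenyl]-3,4-dihydro-2H-chromene-3,4-diol (2,3-trans-3,4-cis) | O[C@H]1c2ccc(OCc3ccccc3)c(OCc3ccccc3)c2O[C@H](c2ccc(OCc3ccccc3)c(OCc3ccccc3)c2)[C@H]1O
F5 | step 6 | (2R,3R,4R)-7,8-bis(benzyloxy)-2-[3,4-bis(benzyloxy)phenyl]-4-chloro-3,4-dihydro-2H-chromen-3-yl acetate (2,3-trans-3,4-trans) | Cl[C@@H]1c2ccc(OCc3ccccc3)c(OCc3ccccc3)c2O[C@H](c2ccc(OCc3ccccc3)c(OCc3ccccc3)c2)[C@H]1OC(C)=O
F6 | step 6 | (2R,3S,4R)-7,8-bis(benzyloxy)-2-[3,4-bis(benzyloxy)phenyl]-4-{3,7,8-tris(benzyloxy)-2-[3,4-bis(benzyloxy)phenyl]-4-oxo-4H-chromen-5-yl}-3,4-dihydro-2H-chromen-3-yl acetate | O=c1c(OCc2ccccc2)c(-c2ccc(OCc3ccccc3)c(OCc3ccccc3)c2)oc2c(OCc3ccccc3)c(OCc3ccccc3)cc([C@@H]3c4ccc(OCc5ccccc5)c(OCc5ccccc5)c4O[C@H](c4ccc(OCc5ccccc5)c(OCc5ccccc5)c4)[C@H]3OC(C)=O)c12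
F7 | step 3 | (E)-1-[3,4-bis(benzyloxy)-2-hydroxyphenyl]-3-[3,4-bis(benzyloxy)phenyl]prop-2-en-1-one | O=C(/C=C/c1ccc(OCc2ccccc2)c(OCc2ccccc2)c1)c1ccc(OCc2ccccc2)c(OCc2ccccc2)c1O
F8 | step 3 | racemic 7,8-bis(benzyloxy)-2-[3,4-bis(benzyloxy)phenyl]-2,3-dihydro-4H-chromen-4-one | O=C1CC(c2ccc(OCc3ccccc3)c(OCc3ccccc3)c2)Oc2c(OCc3ccccc3)c(OCc3ccccc3)ccc12
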